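## Retrosynthetic overview

1. Target ⇐ hydroxyl-directed 1,3-anti reduction of a β-hydroxy enone, then phenol desilylation; the enone C=O becomes the side-chain carbinol.
2. β-Hydroxy enone ⇐ acyl C–C disconnection into a cis-fused tricyclic β-lactone (opened as its Weinreb amide) and an (E)-2-arylvinyllithium made from 4-silyloxybenzaldehyde.
3. β-Lactone ⇐ catalytic asymmetric aldol-lactonization of an aldehyde acid: the C1–C2 bond of the carbocycle and the lactone C–O bond close in the same operation and fix C1 and C2.
4. Aldehyde acid ⇐ Heck coupling of an ortho-iodo arylacetic acid with allyl alcohol ⇐ iodination of homoveratric acid.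
5. Ring order: both benzene rings are bought; the carbocycle and the β-lactone ring form together (step 3); the lactone ring is opened again in step 5.

In step 3, the catalyst pseudoenantiomer that gives the (S)-configured α-carbon in the ammonium-enolate lactone formation from 4 is chosen by trial; the configuration of the lactone must be checked (rotation, Mosher ester after ring opening).

Locants: tetralin numbering (C1 = benzylic stereocentre, C2 = ring carbinol); C1' = side-chain carbinol carbon. Target = (1S,2R,1'R), i.e. cis-1,2 on the ring and a 1,3-anti diol.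

## Route

Step 1
Reactants: 1 (3,4-dimethoxyphenyl)acetic acid (homoveratric acid)
Product: 2 (2-iodo-4,5-dimethoxyphenyl)acetic acid
Conditions: NIS (1.05 equiv), CF3CO2H (0.2 equiv), MeCN, 23 °C
Reagents that add atoms: N-iodosuccinimide, O=C1CCC(=O)N1I
Why: Electrophilic aromatic iodination goes to the position para to the 3-methoxy group and ortho to the CH2CO2H arm, the most activated unhindered site; no stereocentre is involved.

Step 2
Reactants: 2 (2-iodo-4,5-dimethoxyphenyl)acetic acid; 3 allyl alcohol
Product: 4 [4,5-dimethoxy-2-(3-oxopropyl)phenyl]acetic acid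
Conditions: Pd(OAc)2 (5 mol %), Bu4NCl (1 equiv), NaHCO3 (3.5 equiv), DMF, 50 °C
Reagents that add atoms: none
Why: Heck reaction under ligand-free phase-transfer (Jeffery) conditions: the aryl group adds to the terminal alkene carbon and β-hydride elimination toward the carbinol gives the enol and hence the saturated aldehyde, while the carboxylate is a spectator.

Step 3
Reactants: 4 [4,5-dimethoxy-2-(3-oxopropyl)phenyl]acetic acid
Product: 5 (1S,2R)-2-hydroxy-6,7-dimethoxy-1,2,3,4-tetrahydronaphthalene-1-carboxylic acid β-lactone (cis-fused tricycle; C=O on C1; ring O on C2)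
Conditions: 2-chloro-1-methylpyridinium iodide (3 equiv), iPr2NEt (4 equiv), O-trimethylsilylquinine or O-trimethylsilylquinidine (10 mol %; the pseudoenantiomer that gives the drawn configuration), MeCN, 23 °C, slow addition of 4
Reagents that add atoms: none
Why: Nucleophile-catalysed aldol-lactonization, known for aliphatic aldehyde acids and extended here to a benzo-tethered arylacetic acid: the activated acid gives a chiral benzylic ammonium enolate that adds to the tethered aldehyde (six-membered ring) and the aldolate closes the β-lactone with release of the catalyst; a four-membered lactone can only be cis-fused, so C1 and C2 are set together, and the catalyst's face selection of the enolate gives (1S,2R).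

Step 4
Reactants: 6 4-(tert-butyldimethylsilyloxy)benzaldehyde
Product: 7 tert-butyl{4-[(E)-2-iodoethenyl]phenoxy}dimethylsilane
Conditions: CrCl2 (6 equiv), CHI3 (2 equiv), THF, 0 → 23 °C
Reagents that add atoms: iodoform, IC(I)I
Why: Takai olefination: the geminal dichromium species from CHI3 and CrCl2 adds to the aldehyde and eliminates to the (E)-iodoalkene (typically E:Z above 10:1), and the aryl silyl ether is inert.

Step 5
Reactants: 5 β-lactone of step 3; 7 tert-butyl{4-[(E)-2-iodoethenyl]phenoxy}dimethylsilane
Product: 10 (E)-3-[4-(tert-butyldimethylsilyloxy)phenyl]-1-[(1S,2R)-2-hydroxy-6,7-dimethoxy-1,2,3,4-tetrahydronaphthalen-1-yl]prop-2-en-1-one, via Weinreb amide 8 (not isolated), via alkenyllithium 9 (not isolated)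
Conditions: (a) MeONHMe·HCl (1.5 equiv), iPrMgCl (3.0 equiv), THF, −20 °C; (b) 7 (2.5 equiv), t-BuLi (5 equiv), Et2O, −78 °C, then transfer into (a), −78 → −40 °C
Reagents that add atoms: none
Why: Weinreb ketone synthesis run in one pot: the magnesium amide opens the strained lactone at the acyl carbon, and the alkenyllithium (iodine–lithium exchange with retention of E geometry) adds once to give a chelated tetrahedral intermediate that releases the ketone only on quench; C1 and C2 are not touched (C2–O is a spectator alkoxide).

Step 6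
Reactants: 10 β-hydroxy enone of step 5
Product: 12 (1S,2R)-1-[(1R,2E)-1-hydroxy-3-(4-hydroxyphenyl)prop-2-en-1-yl]-6,7-dimethoxy-1,2,3,4-tetrahydronaphthalen-2-ol, via silyl ether diol 11 (not isolated)
Conditions: Me4NBH(OAc)3 (6 equiv), MeCN/AcOH 1:1, −30 → −10 °C; crude 11, then Bu4NF/AcOH (1:1), THF, 0 °C
Reagents that add atoms: none
Why: Evans–Saksena hydroxyl-directed reduction: the C2-OH exchanges onto boron and hydride is delivered intramolecularly through a chair transition state with the styryl group equatorial, giving the 1,3-anti diol, which here is (R) at C1'; buffered fluoride then cleaves only the aryl silyl ether.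

## Compound list

1 | (3,4-dimethoxyphenyl)acetic acid (homoveratric acid) | COc1ccc(CC(=O)O)cc1OC | starting material
2 | (2-iodo-4,5-dimethoxyphenyl)acetic acid | COc1cc(I)c(CC(=O)O)cc1OC | intermediate
3 | allyl alcohol (prop-2-en-1-ol) | C=CCO | starting material
4 | [4,5-dimethoxy-2-(3-oxopropyl)phenyl]acetic acid | COc1cc(CCC=O)c(CC(=O)O)cc1OC | intermediate
5 | (1S,2R)-2-hydroxy-6,7-dimethoxy-1,2,3,4-tetrahydronaphthalene-1-carboxylic acid β-lactone (cis-fused) | COc1cc2c(cc1OC)[C@@H]3C(=O)O[C@@H]3CC2 | intermediate
6 | 4-(tert-butyldimethylsilyloxy)benzaldehyde | CC(C)(C)[Si](C)(C)Oc1ccc(C=O)cc1 | starting material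
7 | tert-butyl{4-[(E)-2-iodoethenyl]phenoxy}dimethylsilane | CC(C)(C)[Si](C)(C)Oc1ccc(/C=C/I)cc1 | intermediate
8 | (1S,2R)-2-hydroxy-N,6,7-trimethoxy-N-methyl-1,2,3,4-tetrahydronaphthalene-1-carboxamide (Weinreb amide; present as its chloromagnesium alkoxide) | COc1cc2c(cc1OC)[C@H](C(=O)N(C)OC)[C@H](O)CC2 | intermediate (not isolated)
9 | (E)-2-[4-(tert-butyldimethylsilyloxy)phenyl]ethenyllithium | [Li]/C=C/c1ccc(O[Si](C)(C)C(C)(C)C)cc1 | intermediate (not isolated)
10 | (E)-3-[4-(tert-butyldimethylsilyloxy)phenyl]-1-[(1S,2R)-2-hydroxy-6,7-dimethoxy-1,2,3,4-tetrahydronaphthalen-1-yl]prop-2-en-1-one | COc1cc2c(cc1OC)[C@H](C(=O)/C=C/c1ccc(O[Si](C)(C)C(C)(C)C)cc1)[C@H](O)CC2 | intermediate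
11 | (1S,2R)-1-{(1R,2E)-3-[4-(tert-butyldimethylsilyloxy)phenyl]-1-hydroxyprop-2-en-1-yl}-6,7-dimethoxy-1,2,3,4-tetrahydronaphthalen-2-ol | COc1cc2c(cc1OC)[C@H]([C@H](O)/C=C/c1ccc(O[Si](C)(C)C(C)(C)C)cc1)[C@H](O)CC2 | intermediate (not isolated)
12 | (1S,2R)-1-[(1R,2E)-1-hydroxy-3-(4-hydroxyphenyl)prop-2-en-1-yl]-6,7-dimethoxy-1,2,3,4-tetrahydronaphthalen-2-ol | COc1cc2c(cc1OC)[C@H]([C@H](O)/C=C/c1ccc(O)cc1)[C@H](O)CC2 | target

## Totals and risks

Total step count: 6. Longest linear sequence: 5 steps (steps 1, 2, 3, 5, 6 from homoveratric acid); step 4 is the one-step side branch.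

Steps most likely to fail:

**Step 3 (aldol-lactonization).** A six-membered ring and an aryl-stabilised enolate both lower the rate. Ketene dimerisation, base-induced E1cB opening of 5 to the dihydronaphthoic acid, or a modest ee are the likely failure modes; a modest ee may be raised by recrystallising 5.

Fallback, setting out from 4 and returning at 8: the carbocycle is closed by a Dieckmann condensation and both ring stereocentres are set by a dynamic kinetic reduction. Oxidation of 4 (NaClO2, NaH2PO4, 2-methyl-2-butene, t-BuOH/H2O) gives 3-[2-(carboxymethyl)-4,5-dimethoxyphenyl]propanoic acid F1. Esterification (MeOH, H2SO4, reflux) gives methyl 3-[4,5-dimethoxy-2-(2-methoxy-2-oxoethyl)phenyl]propanoate F2. NaOMe in toluene closes the ring through the benzylic enolate to methyl 6,7-dimethoxy-2-oxo-1,2,3,4-tetrahydronaphthalene-1-carboxylate F3, whose C1 centre racemises freely. A ketoreductase screened for the cis-(1S,2R) alcohol (NADPH, isopropanol recycling) then gives methyl (1S,2R)-2-hydroxy-6,7-dimethoxy-1,2,3,4-tetrahydronaphthalene-1-carboxylate F4. MeONHMe·HCl/iPrMgCl (THF, −20 °C) converts F4 into 8.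

**Step 5 (one-pot amide formation and alkenylation).** Risks are incomplete lactone opening, enolisation at the benzylic C1 (epimerisation), E/Z leakage from 7, and dehydration of 10 on handling.

Fallback, setting out from 8 (now isolated after aqueous work-up of stage a) and returning at 10: the aryl group is brought in by olefin metathesis instead of as an organolithium. Vinylmagnesium bromide (THF, −78 → 0 °C, inverse quench into cold dilute HCl) gives 1-[(1S,2R)-2-hydroxy-6,7-dimethoxy-1,2,3,4-tetrahydronaphthalen-1-yl]prop-2-en-1-one F5. Cross-metathesis of F5 with commercial 4-(tert-butyldimethylsilyloxy)styrene (second-generation Hoveyda–Grubbs catalyst, CH2Cl2, 40 °C) gives the (E)-enone 10 under neutral conditions.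

**Step 6 (directed reduction and desilylation).** The aryl-conjugated enone is a sluggish acceptor, the electron-rich cinnamyl-type alcohol may ionise in AcOH, and the anti:syn ratio is untested on this ring-constrained substrate.

Fallback, setting out from 10 and returning at 12: an Evans–Tishchenko reduction under neutral conditions (SmI2 15 mol %, acetaldehyde, THF, −10 °C). The C2 hemiacetal delivers hydride intramolecularly to the ketone and gives the 1,3-anti product as the C2 acetate of 11, F6, with the C1' hydroxyl free. K2CO3 in MeOH (23 °C) then removes the acetate and the aryl silyl ether together to give 12.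

## Further compounds

F1 | step 3 | 3-[2-(carboxymethyl)-4,5-dimethoxyphenyl]propanoic acid | COc1cc(CCC(=O)O)c(CC(=O)O)cc1OC
F2 | step 3 | methyl 3-[4,5-dimethoxy-2-(2-methoxy-2-oxoethyl)phenyl]propanoate | COC(=O)CCc1cc(OC)c(OC)cc1CC(=O)OC
F3 | step 3 | methyl 6,7-dimethoxy-2-oxo-1,2,3,4-tetrahydronaphthalene-1-carboxylate (racemic, configurationally labile) | COC(=O)C1C(=O)CCc2cc(OC)c(OC)cc21
F4 | step 3 | methyl (1S,2R)-2-hydroxy-6,7-dimethoxy-1,2,3,4-tetrahydronaphthalene-1-carboxylate | COc1cc2c(cc1OC)[C@H](C(=O)OC)[C@H](O)CC2
F5 | step 5 | 1-[(1S,2R)-2-hydroxy-6,7-dimethoxy-1,2,3,4-tetrahydronaphthalen-1-yl]prop-2-en-1-one | COc1cc2c(cc1OC)[C@H](C(=O)C=C)[C@H](O)CC2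
F6 | step 6 | C2 acetate of 11 (same configuration at C1, C2 and C1'; C1' hydroxyl free) | COc1cc2c(cc1OC)[C@H]([C@H](O)/C=C/c1ccc(O[Si](C)(C)C(C)(C)C)cc1)[C@H](OC(C)=O)CC2
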